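**Plan**
- Retrosynthesis: the two MOM O–C bonds are cut first, then the C1'–C2' and C5'–C6' bonds of ring B (retro-[4+2]) to an aryl ethynyl ketone and a 1-methoxy-3-silyloxybutadiene. The carbinol–alkyne C–C bond then leads back to a benzaldehyde, and the O–CH3 bond and the two aryl–prenyl C–C bonds lead back to 2,4,6-trihydroxybenzaldehyde.
- Enabling feature: ring B is a benzene ring carrying only the ketone carbon (C1') and a hydroxyl para to it (C4'). This is the pattern a 3-silyloxy-1-methoxydiene leaves on an acyl alkyne after loss of methanol.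
- Forward: ring A is bought intact and decorated (C-prenyl at C3/C5, OMe at C4, MOM at O2/O6). The C1 aldehyde is extended to the ethynyl ketone, ring B is built de novo by cycloaddition, and the MOM groups are removed last.
- Stereochemistry: the target has no stereocentre and no stereogenic double bond. The stereocentres of alcohol 7 and cycloadduct 10 are formed racemic and are erased by oxidation and aromatisation.

Key step: step 6

Remark: twofold operations at the two equivalent ring positions (prenylation, MOM protection, MOM cleavage) are written as single steps; mono-functionalised species and salt forms present before aqueous work-up are not counted as separate compounds.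

**Step 1**
Reactants: 1 2,4,6-trihydroxybenzaldehyde; 2 prenyl bromide (1-bromo-3-methylbut-2-ene)
Product: 3 2,4,6-trihydroxy-3,5-bis(3-methylbut-2-en-1-yl)benzaldehyde
Conditions: 2 (2.2 equiv), 10% aq. KOH, 0 °C to rt; cold 1 M citric acid to pH 5
Reagents that add atoms: none
Why: Phenoxide C-alkylation (SN2 at the primary allylic bromide) of an acylphloroglucinol: in water the strongly solvated oxygens of the ambident trianion are poor nucleophiles, so carbon attacks, and C3 and C5 are the only unsubstituted ring carbons, C1 being blocked by the formyl group.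

**Step 2**
Reactants: 3 2,4,6-trihydroxy-3,5-bis(3-methylbut-2-en-1-yl)benzaldehyde
Product: 4 2,6-dihydroxy-4-methoxy-3,5-bis(3-methylbut-2-en-1-yl)benzaldehyde
Conditions: Me2SO4 (1.05 equiv), K2CO3 (1.1 equiv), acetone, rt
Reagents that add atoms: dimethyl sulfate, COS(=O)(=O)OC
Why: Williamson ether synthesis made regioselective by acidity, since the 4-hydroxyl (para to the formyl group and not hydrogen-bonded to it) is deprotonated first by one equivalent of weak base and is O-methylated by the hard electrophile, while the chelated 2- and 6-hydroxyls stay protonated.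

**Step 3**
Reactants: 4 2,6-dihydroxy-4-methoxy-3,5-bis(3-methylbut-2-en-1-yl)benzaldehyde
Product: 5 4-methoxy-2,6-bis(methoxymethoxy)-3,5-bis(3-methylbut-2-en-1-yl)benzaldehyde
Conditions: NaH (2.5 equiv), MOMCl (2.5 equiv), DMF, 0 °C to rt
Reagents that add atoms: chloromethyl methyl ether, COCCl
Why: Williamson-type O-alkylation with an α-chloro ether (MOM protection): irreversible deprotonation by NaH breaks the hydrogen bonds of both ortho-hydroxyls to the carbonyl and the phenoxides react rapidly with MOMCl, the non-enolisable aldehyde, methyl ether and olefins being inert to base.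

**Step 4**
Reactants: 5 4-methoxy-2,6-bis(methoxymethoxy)-3,5-bis(3-methylbut-2-en-1-yl)benzaldehyde; 6 ethynylmagnesium bromide
Product: 7 1-[4-methoxy-2,6-bis(methoxymethoxy)-3,5-bis(3-methylbut-2-en-1-yl)phenyl]prop-2-yn-1-ol (racemic)
Conditions: 6 (1.5 equiv, 0.5 M in THF), THF, 0 °C to rt; aq. NH4Cl
Reagents that add atoms: none
Why: Grignard 1,2-addition of a small, linear alkynyl nucleophile to an aldehyde that stays accessible between its two ortho substituents (the MOM oxygens can chelate magnesium); the carbinol stereocentre is formed as a racemate because step 5 removes it.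

**Step 5**
Reactants: 7 1-[4-methoxy-2,6-bis(methoxymethoxy)-3,5-bis(3-methylbut-2-en-1-yl)phenyl]prop-2-yn-1-ol
Product: 8 1-[4-methoxy-2,6-bis(methoxymethoxy)-3,5-bis(3-methylbut-2-en-1-yl)phenyl]prop-2-yn-1-one
Conditions: activated MnO2 (excess), CH2Cl2, rt
Reagents that add atoms: none
Why: MnO2 oxidation of an activated (propargylic and benzylic) secondary alcohol to the conjugated ynone under neutral, heterogeneous conditions that leave the MOM acetals, prenyl olefins and terminal alkyne untouched.

**Step 6**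
Reactants: 8 1-[4-methoxy-2,6-bis(methoxymethoxy)-3,5-bis(3-methylbut-2-en-1-yl)phenyl]prop-2-yn-1-one; 9 (E)-1-methoxy-3-(trimethylsilyloxy)buta-1,3-diene
Product: 12 (4-hydroxyphenyl)[4-methoxy-2,6-bis(methoxymethoxy)-3,5-bis(3-methylbut-2-en-1-yl)phenyl]methanone, via cyclohexadiene cycloadduct 10 (not isolated), via aryl trimethylsilyl ether 11 (not isolated)
Conditions: 9 (2.5 equiv), toluene, 80 °C; evaporate volatiles; K2CO3 (0.2 equiv), MeOH, 0 °C to rt; aq. NH4Cl
Reagents that add atoms: none
Why: A normal-electron-demand Diels–Alder reaction between the electron-rich diene and the electron-poor terminal ynone proceeds in a concerted, asynchronous way: the CH2 terminus of the diene (largest HOMO coefficient) bonds to the alkyne β-carbon (largest LUMO coefficient) and the methoxy-bearing terminus to the α-carbon. Ring B is closed by this intermolecular [4+2] cycloaddition, which forms the C1'–C2' and C5'–C6' bonds in one event and gives 1,4-cyclohexadiene 10. 1,4-Elimination of methanol (the ring CH2 hydrogens are doubly allylic and vinylogously acidic) aromatises 10 to silyl ether 11, and catalytic carbonate in methanol transfers the silyl group to the solvent to give phenol 12. The closest known reaction type is the benzannulation of acetylenic esters and ketones with 1-methoxy-3-silyloxybutadienes to para-hydroxyaryl carbonyl compounds. The one selectivity needed is para rather than meta placement of the hydroxyl, which the polarity match above secures; the stereocentre of 10 is lost on aromatisation, so no stereocontrol is required. The isolated trisubstituted prenyl olefins are not dienophiles for this diene, and the basic desilylation spares the MOM ethers.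

**Step 7**
Reactants: 12 (4-hydroxyphenyl)[4-methoxy-2,6-bis(methoxymethoxy)-3,5-bis(3-methylbut-2-en-1-yl)phenyl]methanone
Product: 13 vismiaphenone D
Conditions: 3 M aq. HCl–MeOH (1:10), rt; NaHCO3 quench at full conversion
Reagents that add atoms: none
Why: Acid-catalysed acetal cleavage (MOM removal by transacetalisation to methanol): the acetals are protonated and cleaved, assisted by hydrogen bonding of the emerging phenols to the ortho ketone, much faster at room temperature than the trisubstituted olefins are protonated, so the prenyl groups should survive if the reaction is stopped at full conversion.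

**Compound list**
1 | 2,4,6-trihydroxybenzaldehyde | O=Cc1c(O)cc(O)cc1O | starting material
2 | prenyl bromide (1-bromo-3-methylbut-2-ene) | CC(C)=CCBr | starting material
3 | 2,4,6-trihydroxy-3,5-bis(3-methylbut-2-en-1-yl)benzaldehyde | O=Cc1c(O)c(CC=C(C)C)c(O)c(CC=C(C)C)c1O | intermediate
4 | 2,6-dihydroxy-4-methoxy-3,5-bis(3-methylbut-2-en-1-yl)benzaldehyde | COc1c(CC=C(C)C)c(O)c(C=O)c(O)c1CC=C(C)C | intermediate
5 | 4-methoxy-2,6-bis(methoxymethoxy)-3,5-bis(3-methylbut-2-en-1-yl)benzaldehyde | COCOc1c(CC=C(C)C)c(OC)c(CC=C(C)C)c(OCOC)c1C=O | intermediate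
6 | ethynylmagnesium bromide | C#C[Mg]Br | starting material
7 | 1-[4-methoxy-2,6-bis(methoxymethoxy)-3,5-bis(3-methylbut-2-en-1-yl)phenyl]prop-2-yn-1-ol (racemic) | C#CC(O)c1c(OCOC)c(CC=C(C)C)c(OC)c(CC=C(C)C)c1OCOC | intermediate
8 | 1-[4-methoxy-2,6-bis(methoxymethoxy)-3,5-bis(3-methylbut-2-en-1-yl)phenyl]prop-2-yn-1-one | C#CC(=O)c1c(OCOC)c(CC=C(C)C)c(OC)c(CC=C(C)C)c1OCOC | intermediate
9 | (E)-1-methoxy-3-(trimethylsilyloxy)buta-1,3-diene | CO/C=C/C(=C)O[Si](C)(C)C | starting material
10 | [6-methoxy-4-(trimethylsilyloxy)cyclohexa-1,4-dien-1-yl][4-methoxy-2,6-bis(methoxymethoxy)-3,5-bis(3-methylbut-2-en-1-yl)phenyl]methanone (racemic, not isolated) | COC1C=C(O[Si](C)(C)C)CC=C1C(=O)c1c(OCOC)c(CC=C(C)C)c(OC)c(CC=C(C)C)c1OCOC | intermediate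
11 | [4-methoxy-2,6-bis(methoxymethoxy)-3,5-bis(3-methylbut-2-en-1-yl)phenyl][4-(trimethylsilyloxy)phenyl]methanone (not isolated) | COCOc1c(CC=C(C)C)c(OC)c(CC=C(C)C)c(OCOC)c1C(=O)c1ccc(O[Si](C)(C)C)cc1 | intermediate
12 | (4-hydroxyphenyl)[4-methoxy-2,6-bis(methoxymethoxy)-3,5-bis(3-methylbut-2-en-1-yl)phenyl]methanone | COCOc1c(CC=C(C)C)c(OC)c(CC=C(C)C)c(OCOC)c1C(=O)c1ccc(O)cc1 | intermediate
13 | vismiaphenone D ([2,6-dihydroxy-4-methoxy-3,5-bis(3-methylbut-2-en-1-yl)phenyl](4-hydroxyphenyl)methanone) | COc1c(CC=C(C)C)c(O)c(C(=O)c2ccc(O)cc2)c(O)c1CC=C(C)C | target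

**Step count and risks**

Total step count: 7. Longest linear sequence: 7 steps (1 to 13).

Steps most likely to fail:

Step 1. O-Alkylation and geminal C-alkylation of the ambident trianion may outrun the second C-prenylation, so that the ring is dearomatised or mono-prenylated material accumulates. The fallback sets out from 1 and returns at 5, placing the prenyl groups by cross-coupling instead of phenoxide alkylation. Compound 1 would be methylated at O4 (Me2SO4, K2CO3, acetone) to 2,6-dihydroxy-4-methoxybenzaldehyde F1. The two remaining ring positions would be brominated (NBS, 2.1 equiv, MeCN, 0 °C) to 3,5-dibromo-2,6-dihydroxy-4-methoxybenzaldehyde F2. Both hydroxyls would be protected (NaH, MOMCl, DMF) to give 3,5-dibromo-4-methoxy-2,6-bis(methoxymethoxy)benzaldehyde F3. A twofold Stille coupling with tributyl(3-methylbut-2-en-1-yl)stannane (Pd2(dba)3/P(t-Bu)3 cat., dioxane, 90 °C) should then deliver the linear prenyl groups and give 5.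

Step 6. The diene may be lost to hydrolysis or oligomerisation faster than it adds to the ynone, or a conjugate addition of its silyl enol ether terminus may stop short of ring closure. The fallback sets out from 5 and returns at 12; it brings ring B in ready-made and is held in reserve only, since it gives up the ring construction. (4-Bromophenoxy)(tert-butyl)dimethylsilane and Mg in THF would give [4-(tert-butyldimethylsilyloxy)phenyl]magnesium bromide F4. Addition of F4 to aldehyde 5 should give [4-(tert-butyldimethylsilyloxy)phenyl][4-methoxy-2,6-bis(methoxymethoxy)-3,5-bis(3-methylbut-2-en-1-yl)phenyl]methanol F5. MnO2 in CH2Cl2 would oxidise the doubly benzylic alcohol to [4-(tert-butyldimethylsilyloxy)phenyl][4-methoxy-2,6-bis(methoxymethoxy)-3,5-bis(3-methylbut-2-en-1-yl)phenyl]methanone F6, and TBAF in THF at 0 °C would remove the silyl group to give 12.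

Step 7. Acid-promoted addition of the freed ortho-hydroxyls to the protonated prenyl olefins (chroman formation) may compete with acetal cleavage. The fallback sets out from 4 and returns at 13, replacing the acid-labile MOM groups by allyl ethers that are removed with Pd(0).
- Compound 4 with allyl bromide and K2CO3 in DMF at 50 °C should give 4-methoxy-2,6-bis(prop-2-en-1-yloxy)-3,5-bis(3-methylbut-2-en-1-yl)benzaldehyde F7.
- Addition of 6 as in step 4 would give 1-[4-methoxy-2,6-bis(prop-2-en-1-yloxy)-3,5-bis(3-methylbut-2-en-1-yl)phenyl]prop-2-yn-1-ol F8.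
- MnO2 as in step 5 would give 1-[4-methoxy-2,6-bis(prop-2-en-1-yloxy)-3,5-bis(3-methylbut-2-en-1-yl)phenyl]prop-2-yn-1-one F9.
- Cycloaddition with 9 under the conditions of step 6 would pass through [6-methoxy-4-(trimethylsilyloxy)cyclohexa-1,4-dien-1-yl][4-methoxy-2,6-bis(prop-2-en-1-yloxy)-3,5-bis(3-methylbut-2-en-1-yl)phenyl]methanone F10 and [4-methoxy-2,6-bis(prop-2-en-1-yloxy)-3,5-bis(3-methylbut-2-en-1-yl)phenyl][4-(trimethylsilyloxy)phenyl]methanone F11, neither isolated, to (4-hydroxyphenyl)[4-methoxy-2,6-bis(prop-2-en-1-yloxy)-3,5-bis(3-methylbut-2-en-1-yl)phenyl]methanone F12.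
- Tsuji–Trost deallylation of F12 (Pd(PPh3)4 cat., morpholine, THF, rt) leaves the C-bound prenyl groups alone and should give 13 without any acid.

**Further compounds**
F1 | step 1 | 2,6-dihydroxy-4-methoxybenzaldehyde | COc1cc(O)c(C=O)c(O)c1
F2 | step 1 | 3,5-dibromo-2,6-dihydroxy-4-methoxybenzaldehyde | COc1c(Br)c(O)c(C=O)c(O)c1Br
F3 | step 1 | 3,5-dibromo-4-methoxy-2,6-bis(methoxymethoxy)benzaldehyde | COCOc1c(Br)c(OC)c(Br)c(OCOC)c1C=O
F4 | step 6 | [4-(tert-butyldimethylsilyloxy)phenyl]magnesium bromide | CC(C)(C)[Si](C)(C)Oc1ccc([Mg]Br)cc1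
F5 | step 6 | [4-(tert-butyldimethylsilyloxy)phenyl][4-methoxy-2,6-bis(methoxymethoxy)-3,5-bis(3-methylbut-2-en-1-yl)phenyl]methanol (racemic) | COCOc1c(CC=C(C)C)c(OC)c(CC=C(C)C)c(OCOC)c1C(O)c1ccc(O[Si](C)(C)C(C)(C)C)cc1
F6 | step 6 | [4-(tert-butyldimethylsilyloxy)phenyl][4-methoxy-2,6-bis(methoxymethoxy)-3,5-bis(3-methylbut-2-en-1-yl)phenyl]methanone | COCOc1c(CC=C(C)C)c(OC)c(CC=C(C)C)c(OCOC)c1C(=O)c1ccc(O[Si](C)(C)C(C)(C)C)cc1
F7 | step 7 | 4-methoxy-2,6-bis(prop-2-en-1-yloxy)-3,5-bis(3-methylbut-2-en-1-yl)benzaldehyde | C=CCOc1c(CC=C(C)C)c(OC)c(CC=C(C)C)c(OCC=C)c1C=O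
F8 | step 7 | 1-[4-methoxy-2,6-bis(prop-2-en-1-yloxy)-3,5-bis(3-methylbut-2-en-1-yl)phenyl]prop-2-yn-1-ol (racemic) | C#CC(O)c1c(OCC=C)c(CC=C(C)C)c(OC)c(CC=C(C)C)c1OCC=C
F9 | step 7 | 1-[4-methoxy-2,6-bis(prop-2-en-1-yloxy)-3,5-bis(3-methylbut-2-en-1-yl)phenyl]prop-2-yn-1-one | C#CC(=O)c1c(OCC=C)c(CC=C(C)C)c(OC)c(CC=C(C)C)c1OCC=C
F10 | step 7 | [6-methoxy-4-(trimethylsilyloxy)cyclohexa-1,4-dien-1-yl][4-methoxy-2,6-bis(prop-2-en-1-yloxy)-3,5-bis(3-methylbut-2-en-1-yl)phenyl]methanone (racemic, not isolated) | COC1C=C(O[Si](C)(C)C)CC=C1C(=O)c1c(OCC=C)c(CC=C(C)C)c(OC)c(CC=C(C)C)c1OCC=C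
F11 | step 7 | [4-methoxy-2,6-bis(prop-2-en-1-yloxy)-3,5-bis(3-methylbut-2-en-1-yl)phenyl][4-(trimethylsilyloxy)phenyl]methanone (not isolated) | C=CCOc1c(CC=C(C)C)c(OC)c(CC=C(C)C)c(OCC=C)c1C(=O)c1ccc(O[Si](C)(C)C)cc1
F12 | step 7 | (4-hydroxyphenyl)[4-methoxy-2,6-bis(prop-2-en-1-yloxy)-3,5-bis(3-methylbut-2-en-1-yl)phenyl]methanone | C=CCOc1c(CC=C(C)C)c(OC)c(CC=C(C)C)c(OCC=C)c1C(=O)c1ccc(O)cc1
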